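## Retrosynthetic overview

1. Target 17 ← tris-silyl ether 16 (fluoride) ← silyl enol ether 15 by catalytic enantioselective protonation, which sets C3 as the second-to-last event; 15 ← aryl bromide 14 by linear-selective Negishi prenylation at C5'.
2. Key disconnection of 14: bonds C2–C3 and C4–C4a, a formal [4+2] annulation of the aryloxycarbenium ion from (aryloxy)methyl acetate 3 (atoms C2, O1, C8a, C4a) with aryl siloxyalkyne 11 (atoms C3, C4).
3. Enabling feature: C2 is a methylene on the phenolic O1 of the 1,3,5-trioxygenated ring A, so O1 stabilizes a cation at C2 and C4a (ortho to O1, ortho/para to O5 and O7, equivalent to its mirror position) is a strong π-nucleophile; C3–C4 (aryl-bearing carbon next to a ketone) is at the oxidation level of an aryl ynol ether.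
4. Fragment 3 comes from phloroglucinol in two steps; fragment 11 from 5-bromovanillin (methyl transposition, silylation, Colvin alkyne synthesis, acetylide oxidation and O-silylation).
5. Ring order: rings A and B are bought as arenes; ring C is the only ring formed, in the key step.

Key step: step 8

Remark on numbering: isoflavanone numbering (O1, C2, C3, C4, C4a, C5 to C8, C8a; ring B primed) is used for all precursors as well.

Assumption: the sense of induction of the chiral Brønsted acid in step 10 cannot be predicted with certainty for this enol ether; the catalyst is used as the enantiomer that delivers (3S)-16 in a test run.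

## Route

Step 1
Reactants: 1 phloroglucinol
Product: 2 3,5-bis(tert-butyldimethylsilyloxy)phenol
Conditions: TBSCl (2.0 equiv), imidazole, DMF, 0 °C → rt; chromatography
Reagents that add atoms: tert-butyldimethylsilyl chloride, CC(C)(C)[Si](C)(C)Cl
Why: Statistical O-silylation of a threefold-symmetric triphenol should give the bis-silyl ether as the main fraction, separable from the mono- and tris-silyl ethers, which can be recycled.

Step 2
Reactants: 2 3,5-bis(tert-butyldimethylsilyloxy)phenol
Product: 3 [3,5-bis(tert-butyldimethylsilyloxy)phenoxy]methyl acetate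
Conditions: BrCH2OAc, i-Pr2NEt, MeCN, 0 °C → rt
Reagents that add atoms: bromomethyl acetate, CC(=O)OCBr
Why: Williamson-type O-alkylation of the phenol by a very reactive α-halo-ether electrophile under a hindered amine base, which avoids a free phenoxide and thus silyl scrambling.

Step 3
Reactants: 4 5-bromovanillin (3-bromo-4-hydroxy-5-methoxybenzaldehyde)
Product: 5 3-bromo-4,5-dihydroxybenzaldehyde
Conditions: AlCl3, pyridine, CH2Cl2, reflux; aq. HCl
Reagents that add atoms: none
Why: Chelation-assisted demethylation of an ortho-hydroxyanisole, in which the aluminium phenoxide activates the neighbouring methyl ether for SN2 demethylation by pyridine while aldehyde and bromide stay untouched.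

Step 4
Reactants: 5 3-bromo-4,5-dihydroxybenzaldehyde
Product: 6 3-bromo-5-hydroxy-4-methoxybenzaldehyde
Conditions: MeI (1.0 equiv), Li2CO3, DMF, 40 °C
Reagents that add atoms: iodomethane, CI
Why: Regioselective Williamson methylation, since the weak base ionizes only the more acidic 4-OH (para to the aldehyde, ortho to bromine), so the methyl group should land on the oxygen flanked by Br and OH.

Step 5
Reactants: 6 3-bromo-5-hydroxy-4-methoxybenzaldehyde
Product: 7 3-bromo-5-(tert-butyldimethylsilyloxy)-4-methoxybenzaldehyde
Conditions: TBSCl, imidazole, CH2Cl2, rt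
Reagents that add atoms: tert-butyldimethylsilyl chloride, CC(C)(C)[Si](C)(C)Cl
Why: Standard silylation of the remaining phenol gives a protecting group that survives amide bases, the cationic key step and the cross-coupling and is removed at the end together with the ring A silyl ethers.

Step 6
Reactants: 7 3-bromo-5-(tert-butyldimethylsilyloxy)-4-methoxybenzaldehyde
Product: 8 1-bromo-3-(tert-butyldimethylsilyloxy)-5-ethynyl-2-methoxybenzene
Conditions: Me3SiCHN2, LiN(i-Pr)2, THF, -78 °C → rt
Reagents that add atoms: trimethylsilyldiazomethane, C[Si](C)(C)C=[N+]=[N-]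
Why: Colvin rearrangement (one-carbon homologation of an aryl aldehyde to the terminal alkyne with lithiated trimethylsilyldiazomethane), run with an amide base at low temperature so that the aryl bromide and the aryl silyl ether are not touched.

Step 7
Reactants: 8 1-bromo-3-(tert-butyldimethylsilyloxy)-5-ethynyl-2-methoxybenzene
Product: 11 1-bromo-3-(tert-butyldimethylsilyloxy)-2-methoxy-5-[(triisopropylsilyloxy)ethynyl]benzene, via lithium acetylide 9 (not isolated), via lithium ynolate 10 (not isolated)
Conditions: LiN(SiMe3)2, THF, -78 °C; t-BuOOLi (from t-BuOOH and LiN(SiMe3)2), -78 → 0 °C; i-Pr3SiOTf, -78 → 0 °C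
Reagents that add atoms: tert-butyl hydroperoxide, CC(C)(C)OO; triisopropylsilyl trifluoromethanesulfonate, CC(C)[Si](C(C)C)(C(C)C)OS(=O)(=O)C(F)(F)F
Why: Electrophilic oxygenation of a lithium acetylide by a lithium alkyl peroxide gives the ynolate, which the bulky silyl triflate traps on oxygen as a chromatography-stable siloxyalkyne, and the amide base leaves the aryl bromide intact.

Step 8
Reactants: 3 [3,5-bis(tert-butyldimethylsilyloxy)phenoxy]methyl acetate and 11 1-bromo-3-(tert-butyldimethylsilyloxy)-2-methoxy-5-[(triisopropylsilyloxy)ethynyl]benzene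
Product: 14 3-[3-bromo-5-(tert-butyldimethylsilyloxy)-4-methoxyphenyl]-5,7-bis(tert-butyldimethylsilyloxy)-4-(triisopropylsilyloxy)-2H-chromene, via aryloxycarbenium ion 12 (not isolated), via silyl ketenium ion 13 (not isolated)
Conditions: 11 (1.5 equiv), 2,6-di-tert-butyl-4-methylpyridine (1.5 equiv), Me3SiNTf2 (1.1 equiv, slow addition), CH2Cl2, -78 °C; Et3N quench
Reagents that add atoms: none
Why: Proposed new method: Me3SiNTf2 silylates the acetate carbonyl of 3 and expels Me3SiOAc to give the aryloxycarbenium ion 12 (a cationic 2-oxadiene, O1=C2 conjugated with C8a=C4a), the oxygen-polarized β-carbon of siloxyalkyne 11 adds to its methylene carbon (bond C2–C3) to give the O-silyl ketenium ion 13, and C4a of ring A then attacks the ketenium carbon (bond C4–C4a), the hindered pyridine taking the proton of the arenium ion. The closest known reaction types are the oxa-Povarov reaction (aryloxycarbenium ions with alkenes to chromans), the addition of acetal-derived oxocarbenium ions to siloxyalkynes, and the triflimide-promoted carbocyclization of arene-tethered siloxyalkynes to silyl enol ethers of tetralones; what is untested is their merger into one intermolecular formal [4+2] annulation. Ring C closes by a 6-endo-dig Friedel–Crafts attack of the arene on the in-plane acceptor orbital of the ketenium carbon, the topology of the tethered carbocyclization. No stereocenter is formed, because C3 leaves the step sp2-hybridized inside a regiodefined tetrasubstituted silyl enol ether, the substrate that step 10 needs to set C3. The step needs β-regioselectivity at the alkyne (secured by the siloxy oxygen, which stabilizes the ketenium ion far better than the aryl group, whose 4'-methoxy group is twisted out of conjugation by its two ortho substituents, could stabilize a vinyl cation), capture of 12 by the alkyne before it alkylates ring A of a second molecule (secured by the higher π-nucleophilicity of the ynol ether, its excess and the slow generation of 12 at -78 °C), and a single site of ring closure (secured by the symmetry of ring A, whose two positions ortho to O1 are equivalent and each ortho/para to the other two oxygens).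

Step 9
Reactants: 14 3-[3-bromo-5-(tert-butyldimethylsilyloxy)-4-methoxyphenyl]-5,7-bis(tert-butyldimethylsilyloxy)-4-(triisopropylsilyloxy)-2H-chromene
Product: 15 3-[3-(tert-butyldimethylsilyloxy)-4-methoxy-5-(3-methylbut-2-enyl)phenyl]-5,7-bis(tert-butyldimethylsilyloxy)-4-(triisopropylsilyloxy)-2H-chromene
Conditions: prenylzinc bromide (from prenyl bromide, Zn, LiCl), Pd(OAc)2 (2 mol%), CPhos (4 mol%), THF, rt
Reagents that add atoms: prenylzinc bromide, CC(C)=CC[Zn]Br
Why: Negishi coupling of the aryl bromide with an allylic zinc reagent on zerovalent palladium, in which the bulky biarylphosphine enforces reductive elimination at the unsubstituted allyl terminus (linear prenyl, no reverse-prenyl isomer), while the silyl enol ether and the aryl silyl ethers are inert to the organozinc.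

Step 10
Reactants: 15 3-[3-(tert-butyldimethylsilyloxy)-4-methoxy-5-(3-methylbut-2-enyl)phenyl]-5,7-bis(tert-butyldimethylsilyloxy)-4-(triisopropylsilyloxy)-2H-chromene
Product: 16 (3S)-3-[3-(tert-butyldimethylsilyloxy)-4-methoxy-5-(3-methylbut-2-enyl)phenyl]-5,7-bis(tert-butyldimethylsilyloxy)chroman-4-one
Conditions: 3,3'-bis(2,4,6-triisopropylphenyl)-1,1'-binaphthyl-2,2'-diyl N-triflylthiophosphoramide (5 mol%; enantiomer chosen for the 3S product), PhOH (1.2 equiv), toluene, rt
Reagents that add atoms: none
Why: Catalytic enantioselective protonation of a silyl enol ether of a 2-aryl cyclic ketone by a chiral Brønsted acid with phenol as stoichiometric proton source and silyl acceptor, in which the C3 stereocenter is set by face-selective proton delivery inside the chiral ion pair and the non-basic medium keeps the new α-aryl ketone from enolizing.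

Step 11
Reactants: 16 (3S)-3-[3-(tert-butyldimethylsilyloxy)-4-methoxy-5-(3-methylbut-2-enyl)phenyl]-5,7-bis(tert-butyldimethylsilyloxy)chroman-4-one
Product: 17 (3S)-5,7,3'-trihydroxy-4'-methoxy-5'-prenylisoflavanone
Conditions: Et3N·3HF, THF, 0 °C → rt
Reagents that add atoms: none
Why: Fluoride-mediated cleavage of the three aryl silyl ethers under weakly acidic conditions, where neither a phenoxide nor an enolate is formed, so that C3 should keep its configuration and the prenyl alkene and the methyl ether stay untouched.

## Compound list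

1 | phloroglucinol | Oc1cc(O)cc(O)c1 | starting material
2 | 3,5-bis(tert-butyldimethylsilyloxy)phenol | Oc1cc(O[Si](C)(C)C(C)(C)C)cc(O[Si](C)(C)C(C)(C)C)c1 | intermediate
3 | [3,5-bis(tert-butyldimethylsilyloxy)phenoxy]methyl acetate | CC(=O)OCOc1cc(O[Si](C)(C)C(C)(C)C)cc(O[Si](C)(C)C(C)(C)C)c1 | intermediate
4 | 5-bromovanillin (3-bromo-4-hydroxy-5-methoxybenzaldehyde) | COc1cc(C=O)cc(Br)c1O | starting material
5 | 3-bromo-4,5-dihydroxybenzaldehyde | O=Cc1cc(O)c(O)c(Br)c1 | intermediate
6 | 3-bromo-5-hydroxy-4-methoxybenzaldehyde | COc1c(O)cc(C=O)cc1Br | intermediate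
7 | 3-bromo-5-(tert-butyldimethylsilyloxy)-4-methoxybenzaldehyde | COc1c(Br)cc(C=O)cc1O[Si](C)(C)C(C)(C)C | intermediate
8 | 1-bromo-3-(tert-butyldimethylsilyloxy)-5-ethynyl-2-methoxybenzene | COc1c(Br)cc(C#C)cc1O[Si](C)(C)C(C)(C)C | intermediate
9 | lithium acetylide of 8 (formed in the flask) | COc1c(Br)cc(C#C[Li])cc1O[Si](C)(C)C(C)(C)C | intermediate
10 | lithium ynolate, lithium 2-[3-bromo-5-(tert-butyldimethylsilyloxy)-4-methoxyphenyl]ethynolate (formed in the flask) | COc1c(Br)cc(C#CO[Li])cc1O[Si](C)(C)C(C)(C)C | intermediate
11 | 1-bromo-3-(tert-butyldimethylsilyloxy)-2-methoxy-5-[(triisopropylsilyloxy)ethynyl]benzene | COc1c(Br)cc(C#CO[Si](C(C)C)(C(C)C)C(C)C)cc1O[Si](C)(C)C(C)(C)C | intermediate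
12 | aryloxycarbenium ion, [3,5-bis(tert-butyldimethylsilyloxy)phenyl](methylidene)oxonium triflimide (formed in the flask) | C=[O+]c1cc(O[Si](C)(C)C(C)(C)C)cc(O[Si](C)(C)C(C)(C)C)c1.O=S(=O)([N-]S(=O)(=O)C(F)(F)F)C(F)(F)F | intermediate
13 | silyl ketenium ion, O-triisopropylsilyl ketenium triflimide carrying the aryl group and the aryloxymethyl group on the terminal carbon (formed in the flask) | COc1c(Br)cc(C(COc2cc(O[Si](C)(C)C(C)(C)C)cc(O[Si](C)(C)C(C)(C)C)c2)=C=[O+][Si](C(C)C)(C(C)C)C(C)C)cc1O[Si](C)(C)C(C)(C)C.O=S(=O)([N-]S(=O)(=O)C(F)(F)F)C(F)(F)F | intermediate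
14 | 3-[3-bromo-5-(tert-butyldimethylsilyloxy)-4-methoxyphenyl]-5,7-bis(tert-butyldimethylsilyloxy)-4-(triisopropylsilyloxy)-2H-chromene | COc1c(Br)cc(C2=C(O[Si](C(C)C)(C(C)C)C(C)C)c3c(O[Si](C)(C)C(C)(C)C)cc(O[Si](C)(C)C(C)(C)C)cc3OC2)cc1O[Si](C)(C)C(C)(C)C | intermediate
15 | 3-[3-(tert-butyldimethylsilyloxy)-4-methoxy-5-(3-methylbut-2-enyl)phenyl]-5,7-bis(tert-butyldimethylsilyloxy)-4-(triisopropylsilyloxy)-2H-chromene | COc1c(CC=C(C)C)cc(C2=C(O[Si](C(C)C)(C(C)C)C(C)C)c3c(O[Si](C)(C)C(C)(C)C)cc(O[Si](C)(C)C(C)(C)C)cc3OC2)cc1O[Si](C)(C)C(C)(C)C | intermediate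
16 | (3S)-3-[3-(tert-butyldimethylsilyloxy)-4-methoxy-5-(3-methylbut-2-enyl)phenyl]-5,7-bis(tert-butyldimethylsilyloxy)chroman-4-one | COc1c(O[Si](C)(C)C(C)(C)C)cc([C@H]2COc3cc(O[Si](C)(C)C(C)(C)C)cc(O[Si](C)(C)C(C)(C)C)c3C2=O)cc1CC=C(C)C | intermediate
17 | (3S)-5,7,3'-trihydroxy-4'-methoxy-5'-prenylisoflavanone | COc1c(O)cc([C@H]2COc3cc(O)cc(O)c3C2=O)cc1CC=C(C)C | target

## Step count and risks

Total step count: 11 steps. Longest linear sequence: 9 steps (4 to 17, steps 3 to 11).

Steps most likely to fail:

1. Step 8 (Proposed new method). What may go wrong: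
   - Cation 12 may alkylate ring A of a second molecule of 3 faster than the alkyne captures it, which leads to oligomerization.
   - Ketenium ion 13 may be intercepted by the ether oxygen O1 (four-ring closure and fragmentation, an alkyne–carbonyl metathesis pathway) or lose its silyl group before the arene closes.
   - The enol ether may be protodesilylated by adventitious acid.

   Fallback, known chemistry only, setting out from ynolate 10 and acetate 3 and returning at 14. A hydrolytic quench of 10 with dilute aqueous HCl in place of the silyl triflate should give [3-bromo-5-(tert-butyldimethylsilyloxy)-4-methoxyphenyl]acetic acid F1. LiN(SiMe3)2 (2.2 equiv) and Me3SiCl in THF at -78 °C convert it into the bis(trimethylsilyl) ketene acetal F2. This much stronger π-nucleophile is joined to 3 by a Mukaiyama-type addition to the oxocarbenium ion (Me3SiOTf cat., CH2Cl2, -78 °C) to give the trimethylsilyl 2-aryl-3-aryloxypropanoate F3. Aqueous work-up hydrolyses F3 to the 2-aryl-3-aryloxypropanoic acid F4. Intramolecular Friedel–Crafts acylation of the trioxygenated ring ((CF3CO)2O, CH2Cl2, 0 °C) closes ring C to the racemic 3-aryl-chroman-4-one F5. Enol silylation with i-Pr3SiOTf and Et3N in CH2Cl2 then gives 14.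

2. Step 10. What may go wrong: slow turnover because the bulky silyl group is transferred to phenol sluggishly, and insufficient facial discrimination at an enol ether that is conjugated with ring A and crowded by the C5 silyloxy group.

   Fallback, setting out from 15 and returning at 16. Acid hydrolysis of the enol ether (TsOH·H2O cat., THF–H2O, rt) gives the racemic tris-silyl isoflavanone F6. It is resolved by preparative chromatography on a chiral stationary phase to give 16. The unwanted enantiomer is racemized through its enolate (DBU, THF) and returned to the separation.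

3. Step 11. What may go wrong: erosion of enantiomeric purity by enolization of the α-aryl ketone while three silyl ethers are being cleaved (the C5 phenol that appears hydrogen-bonds to the C4 carbonyl and acidifies C3–H), and hydrofluorination of the prenyl alkene on prolonged exposure.

   Fallback, setting out from 15 and returning at 17. The order of the last two events is reversed, so that the stereocenter is created in the final operation. Buffered fluoride (Bu4NF/AcOH 1:1, THF, 0 °C) removes only the three aryl silyl groups and leaves the hindered tetrasubstituted silyl enol ether, giving 3-[3-hydroxy-4-methoxy-5-(3-methylbut-2-enyl)phenyl]-4-(triisopropylsilyloxy)-2H-chromene-5,7-diol F7. The chiral-acid-catalysed protonation of step 10 (same catalyst, phenol as proton source and silyl acceptor, toluene) then delivers 17 directly.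

## Further compounds

F1 | step 8 | [3-bromo-5-(tert-butyldimethylsilyloxy)-4-methoxyphenyl]acetic acid | COc1c(Br)cc(CC(O)=O)cc1O[Si](C)(C)C(C)(C)C
F2 | step 8 | bis(trimethylsilyl) ketene acetal of F1, 1-bromo-5-[2,2-bis(trimethylsilyloxy)ethenyl]-3-(tert-butyldimethylsilyloxy)-2-methoxybenzene | COc1c(Br)cc(C=C(O[Si](C)(C)C)O[Si](C)(C)C)cc1O[Si](C)(C)C(C)(C)C
F3 | step 8 | trimethylsilyl 2-[3-bromo-5-(tert-butyldimethylsilyloxy)-4-methoxyphenyl]-3-[3,5-bis(tert-butyldimethylsilyloxy)phenoxy]propanoate (racemic) | COc1c(Br)cc(C(COc2cc(O[Si](C)(C)C(C)(C)C)cc(O[Si](C)(C)C(C)(C)C)c2)C(=O)O[Si](C)(C)C)cc1O[Si](C)(C)C(C)(C)C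
F4 | step 8 | 2-[3-bromo-5-(tert-butyldimethylsilyloxy)-4-methoxyphenyl]-3-[3,5-bis(tert-butyldimethylsilyloxy)phenoxy]propanoic acid (racemic) | COc1c(Br)cc(C(COc2cc(O[Si](C)(C)C(C)(C)C)cc(O[Si](C)(C)C(C)(C)C)c2)C(O)=O)cc1O[Si](C)(C)C(C)(C)C
F5 | step 8 | 3-[3-bromo-5-(tert-butyldimethylsilyloxy)-4-methoxyphenyl]-5,7-bis(tert-butyldimethylsilyloxy)chroman-4-one (racemic) | COc1c(Br)cc(C2COc3cc(O[Si](C)(C)C(C)(C)C)cc(O[Si](C)(C)C(C)(C)C)c3C2=O)cc1O[Si](C)(C)C(C)(C)C
F6 | step 10 | 3-[3-(tert-butyldimethylsilyloxy)-4-methoxy-5-(3-methylbut-2-enyl)phenyl]-5,7-bis(tert-butyldimethylsilyloxy)chroman-4-one (racemic) | COc1c(O[Si](C)(C)C(C)(C)C)cc(C2COc3cc(O[Si](C)(C)C(C)(C)C)cc(O[Si](C)(C)C(C)(C)C)c3C2=O)cc1CC=C(C)C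
F7 | step 11 | 3-[3-hydroxy-4-methoxy-5-(3-methylbut-2-enyl)phenyl]-4-(triisopropylsilyloxy)-2H-chromene-5,7-diol | COc1c(O)cc(C2=C(O[Si](C(C)C)(C(C)C)C(C)C)c3c(O)cc(O)cc3OC2)cc1CC=C(C)C
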